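The plan disconnects the oxepine ring of the dibenzo[b,f]oxepine core at its ether bond to ring A (the prenylated ring) and at its C-10–C-11 bond. This reveals a salicylate (ring B: phenol oxygen ortho to the future C-10) and an ortho-bromoarylacetate (ring A: halide ortho to the future C-11). A one-pot Ullmann etherification and Dieckmann condensation joins them in a formal [4+3] annulation to the tricyclic β-keto ester. The step exploits that the enol ether carbons C-10 and C-11, shared by oxepine and pyran, are a masked ketone and active methylene; after decarboxylation, prenal condensation and oxa-6π electrocyclisation build the 2H-pyran on these two atoms.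

Key step: step 6

Remark: locants follow dibenzo[b,f]oxepine numbering (ring A C-1 to C-4, O-5, ring B C-6 to C-9, C-10 next to ring B, C-11 next to ring A). The target is achiral; compounds with one stereocentre (11, F2, F4) are racemic.

Step 1
Reactants: 1 2-(2-bromo-4-methoxyphenyl)acetic acid
Product: 3 methyl 2-(2-bromo-4-hydroxyphenyl)acetate, via hydroxy acid 2 (not isolated)
Conditions: BBr3 (3 equiv), CH2Cl2, −78 °C to 25 °C; then MeOH, 65 °C
Reagents that add atoms: methanol (CO)
Why: BBr3 should cleave the aryl methyl ether (Lewis-acid O-demethylation), and the HBr set free on methanol quench should drive Fischer esterification of the arylacetic acid while the aryl bromide stays inert.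

Step 2
Reactants: 3 methyl 2-(2-bromo-4-hydroxyphenyl)acetate
Product: 4 methyl 2-(2-bromo-4-hydroxy-5-iodophenyl)acetate
Conditions: N-iodosuccinimide (1.05 equiv), TsOH·H2O (10 mol %), MeCN, 0 °C to 25 °C
Reagents that add atoms: N-iodosuccinimide (O=C1CCC(=O)N1I)
Why: Electrophilic aromatic iodination of the phenol should occur ortho to the hydroxyl at C-5, the only activated position not flanked by bromine (para is blocked by the acetate side chain), with ester and bromide untouched.

Step 3
Reactants: 4 methyl 2-(2-bromo-4-hydroxy-5-iodophenyl)acetate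
Product: 5 methyl 2-[2-bromo-5-iodo-4-(methoxymethoxy)phenyl]acetate
Conditions: MOMCl (1.5 equiv), iPr2NEt (2 equiv), CH2Cl2, 0 °C to 25 °C
Reagents that add atoms: chloromethyl methyl ether (COCCl)
Why: O-alkylation of the phenol with chloromethyl methyl ether under amine base (MOM protection) should leave the weakly acidic ester α-position and both halides alone.

Step 4
Reactants: 5 methyl 2-[2-bromo-5-iodo-4-(methoxymethoxy)phenyl]acetate; 6 tributyl(3-methylbut-2-en-1-yl)stannane
Product: 7 methyl 2-[2-bromo-4-(methoxymethoxy)-5-(3-methylbut-2-en-1-yl)phenyl]acetate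
Conditions: Pd(PPh3)4 (5 mol %), DMF, 80 °C
Reagents that add atoms: none
Why: Stille cross-coupling, in which zerovalent palladium should insert selectively into the weaker carbon–iodine bond and the allylstannane should deliver the prenyl group at its unsubstituted terminus, keeping the aryl bromide for the key step.

Step 5
Reactants: 8 methyl 2,4-dihydroxybenzoate
Product: 9 methyl 2-hydroxy-4-(methoxymethoxy)benzoate
Conditions: MOMCl (1.05 equiv), K2CO3 (1.2 equiv), acetone, 0 °C to 25 °C
Reagents that add atoms: chloromethyl methyl ether (COCCl)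
Why: Williamson-type MOM protection should be selective for the 4-hydroxyl because the 2-hydroxyl is deactivated by its hydrogen bond to the ortho ester carbonyl.

Step 6
Reactants: 7 methyl 2-[2-bromo-4-(methoxymethoxy)-5-(3-methylbut-2-en-1-yl)phenyl]acetate; 9 methyl 2-hydroxy-4-(methoxymethoxy)benzoate
Product: 11 methyl 3,7-bis(methoxymethoxy)-2-(3-methylbut-2-en-1-yl)-10-oxo-10,11-dihydrodibenzo[b,f]oxepine-11-carboxylate, via diaryl ether diester 10 (not isolated)
Conditions: CuI (10 mol %), N,N-dimethylglycine (30 mol %), Cs2CO3 (2 equiv), 1,4-dioxane, 100 °C; then KOtBu (2.5 equiv), THF, 0 °C to 25 °C, same flask; AcOH quench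
Reagents that add atoms: none
Why: Monovalent copper ligated by N,N-dimethylglycine should couple the aryl bromide of ring A with the free salicylate phenol of ring B (Ullmann-type C–O coupling via a copper phenoxide) to give diaryl ether 10, which makes the ether bond to ring A. KOtBu then deprotonates the arylacetate α-carbon, and the enolate attacks the neighbouring benzoate carbonyl (Dieckmann condensation) with loss of methoxide to form the C-10–C-11 bond, driven by deprotonation of the β-keto ester. The closest known reaction type is the one-pot Ullmann etherification/carbonyl condensation annulation used for dibenzo[b,f]oxepines, here with an ester in place of an aldehyde. The oxepine ring is closed in the second event by a 7-exo-trig acyl substitution, the first event being intermolecular. The new stereocentre C-11 is formed racemic and enolisable and is erased in step 7, so no control is needed. The step needs O-arylation before any enolate chemistry (a ketone enolate next to the aryl bromide could close to a benzofuran) and a single direction of condensation; the weak base of the first stage, the ester level of the nucleophilic carbon, the single free phenol, the single aryl halide and the lack of α-hydrogens in the benzoate should secure both.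

Step 7
Reactants: 11 methyl 3,7-bis(methoxymethoxy)-2-(3-methylbut-2-en-1-yl)-10-oxo-10,11-dihydrodibenzo[b,f]oxepine-11-carboxylate
Product: 12 3,7-bis(methoxymethoxy)-2-(3-methylbut-2-en-1-yl)dibenzo[b,f]oxepin-10(11H)-one
Conditions: LiCl (3 equiv), H2O (2 equiv), DMSO, 140 °C
Reagents that add atoms: none
Why: Krapcho dealkoxycarbonylation, in which chloride demethylates the β-keto ester by SN2 attack and the carboxylate loses CO2, should proceed under near-neutral conditions that spare the MOM ethers, the prenyl group and the seven-membered ketone (no retro-Claisen opening).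

Step 8
Reactants: 12 3,7-bis(methoxymethoxy)-2-(3-methylbut-2-en-1-yl)dibenzo[b,f]oxepin-10(11H)-one; 13 3-methylbut-2-enal
Product: 15 bis(methoxymethyl) ether of the target, via Z-dienone 14 (not isolated)
Conditions: piperidine (0.5 equiv), AcOH (0.5 equiv), 4 Å molecular sieves, toluene, 100 °C
Reagents that add atoms: none
Why: Amine-catalysed Knoevenagel-type aldol condensation of the acidic α-aryl ketone methylene with the iminium ion of prenal should give the dienone, whose alkene geometry equilibrates under the amine, and the Z isomer should close by thermal oxa-6π electrocyclisation to the 2H-pyran, favoured by the gem-dimethyl group and the conjugated dibenzoxepine.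

Step 9
Reactants: 15 bis(methoxymethyl) ether of the target
Product: 16 target
Conditions: NaHSO4 on SiO2, CH2Cl2, 25 °C
Reagents that add atoms: none
Why: Mild heterogeneous Brønsted-acid hydrolysis of the two phenolic MOM acetals in a non-nucleophilic solvent should free both phenols while leaving the dienol ether of the pyran and the ortho-prenyl phenol intact.

Compound list
1 | 2-(2-bromo-4-methoxyphenyl)acetic acid | COc1ccc(CC(=O)O)c(Br)c1 | starting material
2 | 2-(2-bromo-4-hydroxyphenyl)acetic acid | OC(=O)Cc1ccc(O)cc1Br | intermediate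
3 | methyl 2-(2-bromo-4-hydroxyphenyl)acetate | COC(=O)Cc1ccc(O)cc1Br | intermediate
4 | methyl 2-(2-bromo-4-hydroxy-5-iodophenyl)acetate | COC(=O)Cc1cc(I)c(O)cc1Br | intermediate
5 | methyl 2-[2-bromo-5-iodo-4-(methoxymethoxy)phenyl]acetate | COCOc1cc(Br)c(CC(=O)OC)cc1I | intermediate
6 | tributyl(3-methylbut-2-en-1-yl)stannane | CCCC[Sn](CCCC)(CCCC)CC=C(C)C | starting material
7 | methyl 2-[2-bromo-4-(methoxymethoxy)-5-(3-methylbut-2-en-1-yl)phenyl]acetate | COCOc1cc(Br)c(CC(=O)OC)cc1CC=C(C)C | intermediate
8 | methyl 2,4-dihydroxybenzoate | COC(=O)c1ccc(O)cc1O | starting material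
9 | methyl 2-hydroxy-4-(methoxymethoxy)benzoate | COCOc1ccc(C(=O)OC)c(O)c1 | intermediate
10 | methyl 2-[2-(2-methoxy-2-oxoethyl)-5-(methoxymethoxy)-4-(3-methylbut-2-en-1-yl)phenoxy]-4-(methoxymethoxy)benzoate | COC(=O)c1ccc(OCOC)cc1Oc1cc(OCOC)c(CC=C(C)C)cc1CC(=O)OC | intermediate
11 | methyl 3,7-bis(methoxymethoxy)-2-(3-methylbut-2-en-1-yl)-10-oxo-10,11-dihydrodibenzo[b,f]oxepine-11-carboxylate (racemic) | COC(=O)C1C(=O)c2ccc(OCOC)cc2Oc2cc(OCOC)c(CC=C(C)C)cc21 | intermediate
12 | 3,7-bis(methoxymethoxy)-2-(3-methylbut-2-en-1-yl)dibenzo[b,f]oxepin-10(11H)-one | COCOc1ccc2c(c1)Oc1cc(OCOC)c(CC=C(C)C)cc1CC2=O | intermediate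
13 | 3-methylbut-2-enal (prenal) | CC(C)=CC=O | starting material
14 | (11Z)-3,7-bis(methoxymethoxy)-2-(3-methylbut-2-en-1-yl)-11-(3-methylbut-2-en-1-ylidene)dibenzo[b,f]oxepin-10(11H)-one | COCOc1ccc2c(c1)Oc1cc(OCOC)c(CC=C(C)C)cc1/C(=C/C=C(C)C)C2=O | intermediate
15 | bis(methoxymethyl) ether of the target (both phenols of the target as MOM ethers) | CC(C)=CCc1cc2c(cc1OCOC)Oc1cc(OCOC)ccc1C1=C2C=CC(C)(C)O1 | intermediate
16 | target | CC(C)=CCc1cc2c(cc1O)Oc1cc(O)ccc1C1=C2C=CC(C)(C)O1 | target

Total steps: 9
Longest linear sequence: 8 steps (1 → 3 → 4 → 5 → 7 → 11 → 12 → 15 → 16; step 5 runs in parallel)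

Steps most likely to fail

Step 6. The copper-mediated C–O coupling may stall because both partners are ortho-substituted and the phenol is deactivated by its ester, or enolate self-condensation of the arylacetate may overtake ether formation. The fallback sets out from 7 and returns at 11. Miyaura borylation of 7 (B2pin2, Pd(dppf)Cl2, KOAc, dioxane, 90 °C) would give the pinacol boronate methyl 2-[4-(methoxymethoxy)-5-(3-methylbut-2-en-1-yl)-2-(4,4,5,5-tetramethyl-1,3,2-dioxaborolan-2-yl)phenyl]acetate F1. Oxidative Chan–Lam coupling of this boronate with 9 (Cu(OAc)2, pyridine, 4 Å molecular sieves, air, CH2Cl2, 25 °C) would give diaryl ether 10 as an isolated compound. A separate Dieckmann condensation (NaH, THF, 0 °C to 50 °C) would then close it to 11.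

Step 8. The condensation may stop at a ring-open dienone of the wrong alkene geometry that cannot electrocyclise, or prenal may be consumed by self-condensation. The fallback sets out from 12 and returns at 15, and forms the pyran C–O bond by conjugate addition instead. C-acylation of 12 under soft enolisation (MgBr2·OEt2, iPr2NEt, 3-methylbut-2-enoyl chloride, CH2Cl2, 0 °C) would give the β-diketone 3,7-bis(methoxymethoxy)-11-(3-methylbut-2-enoyl)-2-(3-methylbut-2-en-1-yl)dibenzo[b,f]oxepin-10(11H)-one F2. A 6-endo oxa-Michael addition of its C-10 enol oxygen to the dimethyl-substituted enone (K2CO3, MeOH, 25 °C) would give the fused 2,2-dimethyl-2,3-dihydro-4H-pyran-4-one F3. Luche reduction (NaBH4, CeCl3·7H2O, MeOH, 0 °C) would give the racemic allylic alcohol F4, and mild dehydration (PPTS, 4 Å molecular sieves, toluene, 60 °C) would give 15.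

Step 9. The acid may protonate the dienol ether of the pyran, leading to ring opening or solvent addition, or may cyclise the prenyl group onto the neighbouring phenol. The fallback sets out from 12 and returns at 16, moving the acidic deprotection ahead of pyran formation. Treatment of 12 with HCl in MeOH at 40 °C would give the diphenol 3,7-dihydroxy-2-(3-methylbut-2-en-1-yl)dibenzo[b,f]oxepin-10(11H)-one F5. Silylation (TBSCl, imidazole, DMF, 25 °C) would give the bis-silyl ether 3,7-bis[(tert-butyldimethylsilyl)oxy]-2-(3-methylbut-2-en-1-yl)dibenzo[b,f]oxepin-10(11H)-one F6. The prenal annulation under the conditions of step 8 would give the target's bis(tert-butyldimethylsilyl) ether F7, and fluoride cleavage (TBAF, THF, 0 °C) would give 16 without any acid.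

Further compounds
F1 | step 6 | methyl 2-[4-(methoxymethoxy)-5-(3-methylbut-2-en-1-yl)-2-(4,4,5,5-tetramethyl-1,3,2-dioxaborolan-2-yl)phenyl]acetate | COCOc1cc(B2OC(C)(C)C(C)(C)O2)c(CC(=O)OC)cc1CC=C(C)C
F2 | step 8 | 3,7-bis(methoxymethoxy)-11-(3-methylbut-2-enoyl)-2-(3-methylbut-2-en-1-yl)dibenzo[b,f]oxepin-10(11H)-one (racemic) | COCOc1ccc2c(c1)Oc1cc(OCOC)c(CC=C(C)C)cc1C(C(=O)C=C(C)C)C2=O
F3 | step 8 | dihydropyranone analogue of 15 (pyran CH=CH replaced by C(=O)–CH2, carbonyl next to C-11) | CC(C)=CCc1cc2c(cc1OCOC)Oc1cc(OCOC)ccc1C1=C2C(=O)CC(C)(C)O1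
F4 | step 8 | allylic alcohol from reduction of that ketone (racemic) | CC(C)=CCc1cc2c(cc1OCOC)Oc1cc(OCOC)ccc1C1=C2C(O)CC(C)(C)O1
F5 | step 9 | 3,7-dihydroxy-2-(3-methylbut-2-en-1-yl)dibenzo[b,f]oxepin-10(11H)-one | CC(C)=CCc1cc2c(cc1O)Oc1cc(O)ccc1C(=O)C2
F6 | step 9 | 3,7-bis[(tert-butyldimethylsilyl)oxy]-2-(3-methylbut-2-en-1-yl)dibenzo[b,f]oxepin-10(11H)-one | CC(C)=CCc1cc2c(cc1O[Si](C)(C)C(C)(C)C)Oc1cc(O[Si](C)(C)C(C)(C)C)ccc1C(=O)C2
F7 | step 9 | bis(tert-butyldimethylsilyl) ether of the target | CC(C)=CCc1cc2c(cc1O[Si](C)(C)C(C)(C)C)Oc1cc(O[Si](C)(C)C(C)(C)C)ccc1C1=C2C=CC(C)(C)O1
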